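**Strategy**

The dihydropyran is treated as the cyclic enol ether of a δ-hydroxy β-formyl ester, and ring carbon C-4 as the β-carbon of an acrylate whose α-carbon is C-5. Everything rests on one conjugate addition: the acetate CH2 of a benzyl-protected hydroxytyrosol acetate enolate is joined to C-4 of an open-chain (Z)-enoate that already carries the C-2/C-3 stereodiad, with A(1,3) strain directing attack anti to the silyloxyethyl branch. The same operation leaves an enolate exactly on C-5, which is formylated in the flask to supply C-6. Acid then frees O-1 and closes the ring; hydrogenolysis frees the three hydroxyls.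

Key step: step 6

Remarks on the chemistry:
- Atom labels O-1 and C-2 to C-6 are those of the dihydropyran ring of the target and are used for the open-chain precursors as well.
- Methyl (R)-3-hydroxybutanoate and hydroxytyrosol acetate are taken as commercial.
- The β-formyl ester 11 is drawn as the aldehyde tautomer. It should exist mainly as the chelated enol, so its formyl-bearing carbon is left unassigned.

**Route**

Step 1
Reactants: 1 methyl (R)-3-hydroxybutanoate
Product: 3 methyl (2R,3R)-2-[(benzyloxy)methyl]-3-hydroxybutanoate, via dilithium dianion 2 (not isolated)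
Conditions: LiN(i-Pr)2 (2.2 equiv), THF, −78 to −20 °C; then BnOCH2Cl, DMPU, −78 to −20 °C
Reagents that add atoms: benzyl chloromethyl ether, ClCOCc1ccccc1
Why: Fráter–Seebach alkylation: the chelated alkoxide enolate 2 should be alkylated on the face anti to the C-3 methyl group, which sets the new centre anti to the hydroxyl (2R,3R) and so fixes the trans C-2/C-3 relationship of the ring.

Step 2
Reactants: 3 methyl (2R,3R)-2-[(benzyloxy)methyl]-3-hydroxybutanoate
Product: 4 methyl (2R,3R)-2-[(benzyloxy)methyl]-3-[(tert-butyldimethylsilyl)oxy]butanoate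
Conditions: TBSOTf, 2,6-lutidine, CH2Cl2, −78 to 0 °C
Reagents that add atoms: tert-butyldimethylsilyl triflate, CC(C)(C)[Si](C)(C)OS(=O)(=O)C(F)(F)F
Why: Standard silylation of a hindered secondary alcohol; the silyl ether prevents lactonisation of the later (Z)-enoate and enlarges the branch that steers the key step.

Step 3
Reactants: 4 methyl (2R,3R)-2-[(benzyloxy)methyl]-3-[(tert-butyldimethylsilyl)oxy]butanoate
Product: 5 (2R,3R)-2-[(benzyloxy)methyl]-3-[(tert-butyldimethylsilyl)oxy]butanal
Conditions: i-Bu2AlH (1.1 equiv), CH2Cl2, −78 °C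
Reagents that add atoms: none
Why: Partial ester reduction: the tetrahedral aluminium hemiacetal should persist at −78 °C and release the aldehyde only on work-up, and the cold, non-basic medium should leave the α-centre intact.

Step 4
Reactants: 5 (2R,3R)-2-[(benzyloxy)methyl]-3-[(tert-butyldimethylsilyl)oxy]butanal
Product: 6 methyl (2Z,4R,5R)-4-[(benzyloxy)methyl]-5-[(tert-butyldimethylsilyl)oxy]hex-2-enoate
Conditions: (CF3CH2O)2P(O)CH2CO2Me, KN(SiMe3)2, 18-crown-6, THF, −78 °C
Reagents that add atoms: methyl bis(2,2,2-trifluoroethyl)phosphonoacetate, COC(=O)CP(=O)(OCC(F)(F)F)OCC(F)(F)F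
Why: Still–Gennari olefination: fast, irreversible elimination from the kinetic adduct of the electron-poor phosphonate should give the (Z)-enoate, the geometry that the A(1,3) control of step 6 requires.

Step 5
Reactants: 7 hydroxytyrosol acetate (2-(3,4-dihydroxyphenyl)ethyl acetate)
Product: 8 2-[3,4-bis(benzyloxy)phenyl]ethyl acetate
Conditions: BnBr (2.2 equiv), K2CO3, acetone, reflux
Reagents that add atoms: benzyl bromide, BrCc1ccccc1
Why: Williamson etherification of the two phenols; the acetate should survive anhydrous carbonate, and the benzyl ethers are removed together with the third one in the last step.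

Step 6
Reactants: 8 2-[3,4-bis(benzyloxy)phenyl]ethyl acetate; 6 methyl (2Z,4R,5R)-4-[(benzyloxy)methyl]-5-[(tert-butyldimethylsilyl)oxy]hex-2-enoate
Product: 11 1-methyl 5-{2-[3,4-bis(benzyloxy)phenyl]ethyl} (3S)-3-[(2R,3R)-1-(benzyloxy)-3-[(tert-butyldimethylsilyl)oxy]butan-2-yl]-2-formylpentanedioate, via lithium enolate 9 (not isolated), via Michael adduct enolate 10 (not isolated)
Conditions: 8 (1.5 equiv), LiN(i-Pr)2, THF, −78 °C; then 6, THF–DMPU, −78 °C; then HCO2CH2CF3 (excess), −78 to −40 °C; AcOH quench
Reagents that add atoms: 2,2,2-trifluoroethyl formate, O=COCC(F)(F)F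
Why: Michael addition of lithium ester enolate 9 to the β-carbon of (Z)-enoate 6 (the future ring C-4) should give ester enolate 10 regiospecifically on the future C-5, and this kinetic enolate is C-formylated by the formate ester in a crossed Claisen condensation; the closest known reaction types are the Michael addition of lithium ester enolates to α,β-unsaturated esters with in-flask trapping of the adduct enolate, and the Claisen formylation of ester enolates. No ring is closed in this step; the dihydropyran is closed in step 7. The new stereocentre (ring C-4) is controlled by the resident C-3 centre: A(1,3) strain with the cis ester of the (Z)-alkene holds the C-3 hydrogen in the alkene plane, so the two faces of the β-carbon are flanked by the CH2OBn arm and by the branched CH(OTBS)CH3 group, and the enolate should enter past the smaller CH2OBn arm, anti to the silyloxyethyl group, which corresponds to the (4S) configuration of the target. The formyl-bearing carbon is no lasting stereocentre because it becomes sp2 in step 7. The step needs 1,4- over 1,2-addition (low temperature, DMPU cosolvent), facial selectivity (Z geometry and the bulky silyl ether) and formylation at C-5 rather than at the other ester α-carbon (trapping of 10 at −78 °C with the very reactive trifluoroethyl formate before any proton transfer).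

Step 7
Reactants: 11 1-methyl 5-{2-[3,4-bis(benzyloxy)phenyl]ethyl} (3S)-3-[(2R,3R)-1-(benzyloxy)-3-[(tert-butyldimethylsilyl)oxy]butan-2-yl]-2-formylpentanedioate
Product: 13 methyl (2R,3R,4S)-4-(2-{2-[3,4-bis(benzyloxy)phenyl]ethoxy}-2-oxoethyl)-3-[(benzyloxy)methyl]-2-methyl-3,4-dihydro-2H-pyran-5-carboxylate, via lactol 12 (not isolated)
Conditions: HF·pyridine, THF, 0 °C to rt; then TsOH·H2O (cat.), toluene, 4 Å MS, 60 °C
Reagents that add atoms: none
Why: Fluoride desilylation frees O-1, which should add to the formyl carbon in a favoured 6-exo-trig hemiacetalisation to lactol 12, and acid-catalysed dehydration should then give the conjugated enol ether (a vinylogous carbonate) as the thermodynamic sink without touching the three stereocentres.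

Step 8
Reactants: 13 methyl (2R,3R,4S)-4-(2-{2-[3,4-bis(benzyloxy)phenyl]ethoxy}-2-oxoethyl)-3-[(benzyloxy)methyl]-2-methyl-3,4-dihydro-2H-pyran-5-carboxylate
Product: 14 methyl (2R,3R,4S)-4-{2-[2-(3,4-dihydroxyphenyl)ethoxy]-2-oxoethyl}-3-(hydroxymethyl)-2-methyl-3,4-dihydro-2H-pyran-5-carboxylate
Conditions: H2 (1 atm), 10% Pd/C, EtOAc, rt
Reagents that add atoms: none
Why: Hydrogenolysis of the two aryl benzyl ethers and the alkyl benzyl ether under neutral conditions; the trisubstituted push–pull enol ether should resist hydrogenation, and the neutral medium should avoid lactonisation of the freed primary alcohol onto the side-chain ester.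

**Compound list**

1 | methyl (R)-3-hydroxybutanoate | C[C@@H](O)CC(=O)OC | starting material
2 | dilithium alkoxide enolate of 1 | [Li+].[Li+].C[C@@H]([O-])C=C([O-])OC | intermediate
3 | methyl (2R,3R)-2-[(benzyloxy)methyl]-3-hydroxybutanoate | O[C@H](C)[C@@H](COCc1ccccc1)C(=O)OC | intermediate
4 | methyl (2R,3R)-2-[(benzyloxy)methyl]-3-[(tert-butyldimethylsilyl)oxy]butanoate | CC(C)(C)[Si](C)(C)O[C@H](C)[C@@H](COCc1ccccc1)C(=O)OC | intermediate
5 | (2R,3R)-2-[(benzyloxy)methyl]-3-[(tert-butyldimethylsilyl)oxy]butanal | CC(C)(C)[Si](C)(C)O[C@H](C)[C@@H](COCc1ccccc1)C=O | intermediate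
6 | methyl (2Z,4R,5R)-4-[(benzyloxy)methyl]-5-[(tert-butyldimethylsilyl)oxy]hex-2-enoate | CC(C)(C)[Si](C)(C)O[C@H](C)[C@@H](COCc1ccccc1)/C=C\C(=O)OC | intermediate
7 | hydroxytyrosol acetate, 2-(3,4-dihydroxyphenyl)ethyl acetate | CC(=O)OCCc1ccc(O)c(O)c1 | starting material
8 | 2-[3,4-bis(benzyloxy)phenyl]ethyl acetate | CC(=O)OCCc1ccc(OCc2ccccc2)c(OCc2ccccc2)c1 | intermediate
9 | lithium enolate of 8 | [Li+].C=C([O-])OCCc1ccc(OCc2ccccc2)c(OCc2ccccc2)c1 | intermediate
10 | lithium ester enolate of the Michael adduct (enolate on the carbon α to the methyl ester, future C-5) | [Li+].CC(C)(C)[Si](C)(C)O[C@H](C)[C@@H](COCc1ccccc1)[C@@H](C=C([O-])OC)CC(=O)OCCc1ccc(OCc2ccccc2)c(OCc2ccccc2)c1 | intermediate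
11 | 1-methyl 5-{2-[3,4-bis(benzyloxy)phenyl]ethyl} (3S)-3-[(2R,3R)-1-(benzyloxy)-3-[(tert-butyldimethylsilyl)oxy]butan-2-yl]-2-formylpentanedioate (C-2 unassigned, enol tautomers) | CC(C)(C)[Si](C)(C)O[C@H](C)[C@@H](COCc1ccccc1)[C@@H](C(C=O)C(=O)OC)CC(=O)OCCc1ccc(OCc2ccccc2)c(OCc2ccccc2)c1 | intermediate
12 | methyl (2R,3R,4S)-4-(2-{2-[3,4-bis(benzyloxy)phenyl]ethoxy}-2-oxoethyl)-3-[(benzyloxy)methyl]-6-hydroxy-2-methyloxane-5-carboxylate (lactol, C-5 and C-6 unassigned) | COC(=O)C1C(O)O[C@H](C)[C@@H](COCc2ccccc2)[C@@H]1CC(=O)OCCc1ccc(OCc2ccccc2)c(OCc2ccccc2)c1 | intermediate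
13 | methyl (2R,3R,4S)-4-(2-{2-[3,4-bis(benzyloxy)phenyl]ethoxy}-2-oxoethyl)-3-[(benzyloxy)methyl]-2-methyl-3,4-dihydro-2H-pyran-5-carboxylate | COC(=O)C1=CO[C@H](C)[C@@H](COCc2ccccc2)[C@@H]1CC(=O)OCCc1ccc(OCc2ccccc2)c(OCc2ccccc2)c1 | intermediate
14 | methyl (2R,3R,4S)-4-{2-[2-(3,4-dihydroxyphenyl)ethoxy]-2-oxoethyl}-3-(hydroxymethyl)-2-methyl-3,4-dihydro-2H-pyran-5-carboxylate | COC(=O)C1=CO[C@H](C)[C@@H](CO)[C@@H]1CC(=O)OCCc1ccc(O)c(O)c1 | target

**Step count and risks**

Total steps: 8. Longest linear sequence: 7 (steps 1–4 and 6–8; step 5 prepares the second fragment).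

Steps most likely to fail:

1. Step 6. The simple (Z)-enoate is only a moderate acceptor. Competing 1,2-attack on the methyl ester, γ-deprotonation of the enoate, weak facial discrimination, or proton transfer between the two ester α-positions before formylation would all erode the step. The fallback sets out from aldehyde 5 and comes back at formyl ester 11. Knoevenagel condensation of 5 with S-ethyl O-methyl thiomalonate (TiCl4, pyridine, THF, 0 °C) would give methyl (4R,5R)-4-[(benzyloxy)methyl]-5-[(tert-butyldimethylsilyl)oxy]-2-[(ethylsulfanyl)carbonyl]hex-2-enoate F1. This doubly activated alkene should accept enolate 9 at −78 °C without 1,2-addition, still under A(1,3) control because one acyl group is always cis to C-3, to give 1-methyl 5-{2-[3,4-bis(benzyloxy)phenyl]ethyl} (3S)-3-[(2R,3R)-1-(benzyloxy)-3-[(tert-butyldimethylsilyl)oxy]butan-2-yl]-2-[(ethylsulfanyl)carbonyl]pentanedioate F2. Fukuyama reduction of the thioester (Et3SiH, 10% Pd/C, acetone, rt) would then give the aldehyde, which is compound 11.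

2. Step 1. The chloromethyl ether may alkylate the alkoxide oxygen, react sluggishly at carbon, or give lower anti selectivity than simple alkyl halides. The fallback sets out from 1 and comes back at 3. Dianion 2 is intercepted with monomeric formaldehyde (aldol-type hydroxymethylation, again anti to the C-3 methyl) to give methyl (2R,3R)-3-hydroxy-2-(hydroxymethyl)butanoate F3. The primary hydroxyl is then benzylated selectively through the dibutylstannylene acetal (Bu2SnO, toluene, reflux; then BnBr, CsF, DMF) to return to 3.

3. Step 8. Over-reduction of the enol-ether double bond, or lactonisation of the freed alcohol on an acidic catalyst surface, could accompany the triple debenzylation. The fallback sets out from 13 and comes back at 14 directly, by Lewis-acid debenzylation with a cation scavenger (BCl3, pentamethylbenzene, CH2Cl2, −78 °C), which uses no hydrogen; it makes no new compound (F0).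

**Further compounds**

F1 | step 6 | methyl (4R,5R)-4-[(benzyloxy)methyl]-5-[(tert-butyldimethylsilyl)oxy]-2-[(ethylsulfanyl)carbonyl]hex-2-enoate (E/Z mixture) | CC(C)(C)[Si](C)(C)O[C@H](C)[C@@H](COCc1ccccc1)C=C(C(=O)OC)C(=O)SCC
F2 | step 6 | 1-methyl 5-{2-[3,4-bis(benzyloxy)phenyl]ethyl} (3S)-3-[(2R,3R)-1-(benzyloxy)-3-[(tert-butyldimethylsilyl)oxy]butan-2-yl]-2-[(ethylsulfanyl)carbonyl]pentanedioate | CC(C)(C)[Si](C)(C)O[C@H](C)[C@@H](COCc1ccccc1)[C@@H](C(C(=O)OC)C(=O)SCC)CC(=O)OCCc1ccc(OCc2ccccc2)c(OCc2ccccc2)c1
F3 | step 1 | methyl (2R,3R)-3-hydroxy-2-(hydroxymethyl)butanoate | O[C@H](C)[C@@H](CO)C(=O)OC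
F0 | step 8 | none | none
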